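## Retrosynthetic overview

1. Ring B is closed last: the C1–C8 bond forms by attack of the C-1 enol carbon of monocycle 13 on the C-8 tertiary cation, relayed through O-9 pyran 15.
2. 13 comes from 8 by removal of the CO2Me block at C-1, thermodynamic setting of C-7 in the O-9 hemiketal, methyl addition (C-8) and C-1 prenylation.
3. The C-5 quaternary centre comes from asymmetric dearomative geranylation of aromatic 6 (C-1 blocked by CO2Me, C-3 by the aroyl group).
4. 6 comes from Michael addition of acylphloroglucinol ester 3 to α-methylene geranylacetone 5; 3 comes from Friedel–Crafts acylation of 1 with 2.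
5. Ring order: the aromatic ring is bought, dearomatised at step 4, and ring B is formed at step 8.

Atom numbers C-1 to C-9 are those of the bicyclo[3.3.1]nonane core of the target (C-5 and C-7 bear geranyl, C-1 bears prenyl, C-8 is CMe2, C-9 is the bridging ketone).

Assumption: the (S,S)-ligand of step 4 is taken to give the 5S centre; if the first run shows the opposite sense, the (R,R)-ligand is used with nothing else changed.

## Route

Step 1
Reactants: 1 methyl 2,4,6-trihydroxybenzoate; 2 3,4-dihydroxybenzoic acid
Product: 3 methyl 3-(3,4-dihydroxybenzoyl)-2,4,6-trihydroxybenzoate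
Conditions: P2O5 in MeSO3H (Eaton's reagent), 60 °C; then ice–water
Reagents that add atoms: none
Why: Friedel–Crafts acylation of the electron-rich ring by the activated acid; the two free ring positions of 1 are equivalent, the product is deactivated toward a second acylation, and no stereocentre is formed.

Step 2
Reactants: 4 (E)-geranylacetone
Product: 5 (5E)-6,10-dimethyl-3-methylideneundeca-5,9-dien-2-one
Conditions: (CH2O)n, N-methylanilinium trifluoroacetate, THF, reflux
Reagents that add atoms: paraformaldehyde (as formaldehyde), C=O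
Why: Mannich condensation–elimination (α-methylenation of a ketone) through the more substituted enol puts the methylene on C-3 and leaves the (E)-olefin untouched; no stereocentre.

Step 3
Reactants: 3 methyl 3-(3,4-dihydroxybenzoyl)-2,4,6-trihydroxybenzoate; 5 (5E)-6,10-dimethyl-3-methylideneundeca-5,9-dien-2-one
Product: 6 methyl 3-[(4E)-2-acetyl-5,9-dimethyldeca-4,8-dien-1-yl]-5-(3,4-dihydroxybenzoyl)-2,4,6-trihydroxybenzoate (both epimers at the acetyl-bearing carbon; in equilibrium with its cyclic hemiketal)
Conditions: Et3N (0.2 equiv), MeCN, 40 °C, argon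
Reagents that add atoms: none
Why: Michael addition of the only free ring carbon of the strongly acidic diacyl-phloroglucinol to the exo-methylene ketone (the catechol is not ionised by the catalytic amine and O-addition is reversible); the new α-keto centre (future C-7) forms as an epimerisable mixture that is set in step 5.

Step 4
Reactants: 6 the Michael adduct; 7 geranyl acetate
Product: 8 methyl (5S)-5-[(4E)-2-acetyl-5,9-dimethyldeca-4,8-dien-1-yl]-3-(3,4-dihydroxybenzoyl)-5-[(2E)-3,7-dimethylocta-2,6-dien-1-yl]-2,4-dihydroxy-6-oxocyclohexa-1,3-diene-1-carboxylate (epimer mixture at the acetyl-bearing carbon)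
Conditions: Pd2(dba)3·CHCl3 (2.5 mol %), N,N'-[(1S,2S)-cyclohexane-1,2-diyl]bis[2-(diphenylphosphanyl)benzamide] (7.5 mol %), Et3N (1.1 equiv), CH2Cl2, 0 → 23 °C
Reagents that add atoms: none
Why: Tsuji–Trost asymmetric allylic alkylation used as a dearomatisation: the phloroglucinolate attacks the unsubstituted terminus of the π-geranyl complex of zerovalent palladium at the only available ring carbon (the ester- and aroyl-bearing carbons are deactivated and O-allylation, including that of the catechol, is reversible), the (E)-geometry is kept, and the chiral ligand selects one enantiotopic face of the planar nucleophile, setting C-5 as S.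

Step 5
Reactants: 8 the dearomatised keto ester
Product: 10 (6S)-6-[(2S,4E)-2-acetyl-5,9-dimethyldeca-4,8-dien-1-yl]-4-(3,4-dihydroxybenzoyl)-6-[(2E)-3,7-dimethylocta-2,6-dien-1-yl]-3,5-dihydroxycyclohexa-2,4-dien-1-one (exists mainly as its cyclic O-9 hemiketal), via carboxylic acid 9 (not isolated)
Conditions: Me3SnOH (8 equiv), ClCH2CH2Cl, 70 °C; then 1 M HCl, 23 °C; then pyridinium p-toluenesulfonate (10 mol %), CH2Cl2, 23 °C
Reagents that add atoms: none
Why: mild ester hydrolysis and spontaneous decarboxylation of the vinylogous β-keto acid free C-1 without the strong base that would trigger retro-Michael cleavage, and acid-catalysed epimerisation of the α-keto centre through the cyclic hemiketal/enol ether then gives the thermodynamic isomer, in which the hemiketal uses O-9 (the aroyl-dione chelate stays intact and there is no clash with the aroyl group) and the C-7 geranyl is equatorial and trans to the axial C-5 geranyl, which is 7S.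

Step 6
Reactants: 10 the C-1-unsubstituted ketone
Product: 11 (6S)-4-(3,4-dihydroxybenzoyl)-6-[(2E)-3,7-dimethylocta-2,6-dien-1-yl]-3,5-dihydroxy-6-[(2S,4E)-2-(2-hydroxypropan-2-yl)-5,9-dimethyldeca-4,8-dien-1-yl]cyclohexa-2,4-dien-1-one
Conditions: MeMgBr (8 equiv), CeCl3 (8 equiv), THF, −78 → −40 °C; then aq. NH4Cl
Reagents that add atoms: methylmagnesium bromide, C[Mg]Br
Why: organocerium (Grignard/CeCl3) 1,2-addition to the side-chain methyl ketone, the only carbonyl that is not part of an enolate after the four OH groups are deprotonated, outruns α-deprotonation, so the gem-dimethyl carbinol (future C-8) forms and C-7 is now fixed as S.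

Step 7
Reactants: 11 the tertiary alcohol; 12 prenyl acetate
Product: 13 (6S)-4-(3,4-dihydroxybenzoyl)-6-[(2E)-3,7-dimethylocta-2,6-dien-1-yl]-3,5-dihydroxy-6-[(2S,4E)-2-(2-hydroxypropan-2-yl)-5,9-dimethyldeca-4,8-dien-1-yl]-2-(3-methylbut-2-en-1-yl)cyclohexa-2,4-dien-1-one
Conditions: Pd(PPh3)4 (5 mol %), Et3N (1.1 equiv), THF, 23 °C
Reagents that add atoms: none
Why: Tsuji–Trost allylation in which the vinylogous-acid enolate attacks the unsubstituted terminus of the π-prenyl complex at C-1, the only unsubstituted enol carbon, to give the linear prenyl group (O-allylation is reversible; 1.05 equiv of 12 limits double prenylation); no new stereocentre.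

Step 8
Reactants: 13 the monocyclic polyprenylated acylphloroglucinol
Product: 16 oblongifolin D, via C-8 carbocation 14 (not isolated), via O-9 pyran 15 (not isolated)
Conditions: Sc(OTf)3 (10 mol %), (CF3)2CHOH/CH2Cl2 (1:4), −30 → 0 °C
Reagents that add atoms: none
Why: Proposed new method: the Lewis acid in the ionising, non-nucleophilic fluoroalcohol ionises the tertiary carbinol faster than it activates the trisubstituted olefins, the C-8 cation is first trapped by the neighbouring O-9 to give pyran 15, and reversible re-ionisation of this tertiary alkyl enol ether lets C-8 move from O-9 to the adjacent enol carbon C-1 through a boat-like ring B with the C-7 geranyl pseudo-equatorial, which forms the C1–C8 bond irreversibly, fixes C-1 because the one-carbon bridge must be cis-fused to the C-5 centre, and leaves C-7 endo; the closest known reaction types are the acid-mediated biomimetic cationic cyclisation of dearomatised prenylated acylphloroglucinols and the Lewis-acid O→C rearrangement (tert-alkylation) of tertiary alkyl enol ethers.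

## Compound list

1 | methyl 2,4,6-trihydroxybenzoate | COC(=O)c1c(O)cc(O)cc1O | starting material
2 | 3,4-dihydroxybenzoic acid | OC(=O)c1ccc(O)c(O)c1 | starting material
3 | methyl 3-(3,4-dihydroxybenzoyl)-2,4,6-trihydroxybenzoate | COC(=O)c1c(O)cc(O)c(C(=O)c2ccc(O)c(O)c2)c1O | intermediate
4 | (E)-geranylacetone, (5E)-6,10-dimethylundeca-5,9-dien-2-one | CC(=O)CC/C=C(\C)CCC=C(C)C | starting material
5 | (5E)-6,10-dimethyl-3-methylideneundeca-5,9-dien-2-one | CC(=O)C(=C)C/C=C(\C)CCC=C(C)C | intermediate
6 | methyl 3-[(4E)-2-acetyl-5,9-dimethyldeca-4,8-dien-1-yl]-5-(3,4-dihydroxybenzoyl)-2,4,6-trihydroxybenzoate, epimer mixture at the acetyl-bearing carbon | COC(=O)c1c(O)c(CC(C(C)=O)C/C=C(\C)CCC=C(C)C)c(O)c(C(=O)c2ccc(O)c(O)c2)c1O | intermediate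
7 | geranyl acetate | CC(=O)OC/C=C(\C)CCC=C(C)C | starting material
8 | methyl (5S)-5-[(4E)-2-acetyl-5,9-dimethyldeca-4,8-dien-1-yl]-3-(3,4-dihydroxybenzoyl)-5-geranyl-2,4-dihydroxy-6-oxocyclohexa-1,3-diene-1-carboxylate, epimer mixture at the acetyl-bearing carbon | CC(=O)C(C/C=C(\C)CCC=C(C)C)C[C@]1(C/C=C(\C)CCC=C(C)C)C(=O)C(C(=O)OC)=C(O)C(C(=O)c2ccc(O)c(O)c2)=C1O | intermediate
9 | carboxylic acid of 8 (CO2H in place of CO2Me, 5S) | CC(=O)C(C/C=C(\C)CCC=C(C)C)C[C@]1(C/C=C(\C)CCC=C(C)C)C(=O)C(C(=O)O)=C(O)C(C(=O)c2ccc(O)c(O)c2)=C1O | intermediate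
10 | (6S)-6-[(2S,4E)-2-acetyl-5,9-dimethyldeca-4,8-dien-1-yl]-4-(3,4-dihydroxybenzoyl)-6-geranyl-3,5-dihydroxycyclohexa-2,4-dien-1-one | CC(=O)[C@@H](C/C=C(\C)CCC=C(C)C)C[C@]1(C/C=C(\C)CCC=C(C)C)C(=O)C=C(O)C(C(=O)c2ccc(O)c(O)c2)=C1O | intermediate
11 | (6S)-4-(3,4-dihydroxybenzoyl)-6-geranyl-3,5-dihydroxy-6-[(2S,4E)-2-(2-hydroxypropan-2-yl)-5,9-dimethyldeca-4,8-dien-1-yl]cyclohexa-2,4-dien-1-one | CC(C)(O)[C@@H](C/C=C(\C)CCC=C(C)C)C[C@]1(C/C=C(\C)CCC=C(C)C)C(=O)C=C(O)C(C(=O)c2ccc(O)c(O)c2)=C1O | intermediate
12 | prenyl acetate, 3-methylbut-2-en-1-yl acetate | CC(=O)OCC=C(C)C | starting material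
13 | 2-prenyl derivative of 11 (same 6S and side-chain 2S centres) | CC(C)(O)[C@@H](C/C=C(\C)CCC=C(C)C)C[C@]1(C/C=C(\C)CCC=C(C)C)C(=O)C(CC=C(C)C)=C(O)C(C(=O)c2ccc(O)c(O)c2)=C1O | intermediate
14 | C-8 tertiary carbocation from 13 (stereocentres as in 13) | C[C+](C)[C@@H](C/C=C(\C)CCC=C(C)C)C[C@]1(C/C=C(\C)CCC=C(C)C)C(=O)C(CC=C(C)C)=C(O)C(C(=O)c2ccc(O)c(O)c2)=C1O | intermediate
15 | O-9 pyran isomer of 16: 6-(3,4-dihydroxybenzoyl)-3,4a-digeranyl-5-hydroxy-2,2-dimethyl-8-prenyl-3,4-dihydro-2H-chromen-7(4aH)-one, stereocentres as in 13 (3-geranyl equatorial, trans to the 4a-geranyl) | CC1(C)OC2=C(CC=C(C)C)C(=O)C(C(=O)c3ccc(O)c(O)c3)=C(O)[C@]2(C/C=C(\C)CCC=C(C)C)C[C@@H]1C/C=C(\C)CCC=C(C)C | intermediate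
16 | oblongifolin D, (1S,5S,7S) in core numbering for the tautomer drawn; C-7 geranyl endo | CC(C)=CCC/C(C)=C/C[C@H]1C[C@]2(C/C=C(\C)CCC=C(C)C)C(=O)[C@@](CC=C(C)C)(C(=O)C(C(=O)c3ccc(O)c(O)c3)=C2O)C1(C)C | target

## Step count and risks

Total steps: 8. Longest linear sequence: 7 (steps 1, 3, 4, 5, 6, 7, 8 from compound 1); step 2 is the one side step.

The three steps most likely to fail:

**Step 8 (cationic ring closure).** The cation may stop at pyran 15, be caught by the C-5 geranyl olefin, close onto C-3, or lose the C-7 hydrogen and scramble C-7. The endo closure also needs a boat-like ring B. Fallback: it sets out from 13 and comes back to the route at 15. Compound 13 is dehydrated toward the methyl groups with methyl N-(triethylammoniumsulfonyl)carbamate (Burgess reagent, benzene, 50 °C) to give isopropenyl monocycle F1. The C-8 centre is then generated without any acid by hydrogen-atom transfer from a cobalt hydride to the 1,1-disubstituted olefin only: the (salen)cobalt complex C36H52CoN2O2 (divalent cobalt), PhSiH3 and N-fluoro-2,4,6-trimethylpyridinium tetrafluoroborate in CH2Cl2 at 0 °C. Oxidation of the tertiary radical to the cation and capture by O-9 give pyran 15 as an isolated compound, which is then submitted alone to the O→C shift of step 8 at low temperature.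

**Step 4 (asymmetric dearomative geranylation).** The enantioselectivity on this hindered, ring-chain tautomeric nucleophile is untested, and some loss of (E)-geometry or O-allylation is possible. Fallback: it sets out from 3 and comes back to the route at 8. Compound 3 is first C-geranylated at its only free ring carbon with 7 under achiral zerovalent palladium catalysis (Pd(PPh3)4, Et3N, THF) to give aromatic geranyl ester F2. The C-5 quaternary centre is then created by an enantioselective dearomative Michael addition of F2 to enone 5 under chiral phase-transfer catalysis (N-(9-anthracenylmethyl)cinchonidinium or -cinchoninium bromide, whichever has the appropriate handedness for 5S; CsOH·H2O, CH2Cl2, −50 °C), which gives 8.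

**Step 5 (ester removal and setting of C-7).** The hindered, chelated ester may hydrolyse slowly, the dearomatised Michael adduct can undergo retro-Michael cleavage if the medium becomes basic, and the O-9 over O-4 hemiketal preference that sets C-7 may be incomplete. Fallback: it sets out from 6 and comes back to the route at 10. The methyl ester is saponified at the aromatic stage (LiOH, THF–H2O, 23 °C), where retro-Michael cleavage cannot occur, to give carboxylic acid F3, which is kept as its lithium salt. The asymmetric geranylation of step 4 is run on this carboxylate (C-1 is still blocked), and acidification then lets acid 9 lose CO2 to give 10. The C-7 epimers are equilibrated as in step 5, and any minor epimer is removed after step 6.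

## Further compounds

F1 | step 8 | isopropenyl monocycle: 13 with prop-1-en-2-yl in place of 2-hydroxypropan-2-yl (stereocentres as in 13) | CC(=C)[C@@H](C/C=C(\C)CCC=C(C)C)C[C@]1(C/C=C(\C)CCC=C(C)C)C(=O)C(CC=C(C)C)=C(O)C(C(=O)c2ccc(O)c(O)c2)=C1O
F2 | step 4 | aromatic geranyl ester: methyl 3-(3,4-dihydroxybenzoyl)-5-[(2E)-3,7-dimethylocta-2,6-dien-1-yl]-2,4,6-trihydroxybenzoate | COC(=O)c1c(O)c(C/C=C(\C)CCC=C(C)C)c(O)c(C(=O)c2ccc(O)c(O)c2)c1O
F3 | step 5 | carboxylic acid: 3-[(4E)-2-acetyl-5,9-dimethyldeca-4,8-dien-1-yl]-5-(3,4-dihydroxybenzoyl)-2,4,6-trihydroxybenzoic acid (handled as its lithium salt, epimer mixture at the acetyl-bearing carbon) | OC(=O)c1c(O)c(CC(C(C)=O)C/C=C(\C)CCC=C(C)C)c(O)c(C(=O)c2ccc(O)c(O)c2)c1O
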